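**Plan**

- Retrosynthesis: the O4 methyl ether and the C7 prenyl group (from allyl, from CO2H) are taken back first. Ring B is then cut at C1–C8, the carboxyl carbon on C7 leaving as CO. The quaternary C5–C6 bond is cut by a retro-Claisen shift to an aryl prenyl ether, and the O-prenyl, O-methyl and two C-prenyl bonds lead back to 2,4,6-trihydroxybenzophenone.
- Forward: ring A (C1–C2–C3–C4–C5–C9) is the arene of the starting material and is dearomatised at C5 by a [3,3] shift. Ring B (C1–C8–C7–C6–C5–C9) is closed on it by a palladium-mediated enol–alkene carbocyclisation with CO capture. Decarboxylative allylation, metathesis and demethylation finish the route.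
- Enabling feature: in dienone 5 the only monosubstituted alkene (C7=C8 of the 2-methylbut-3-en-2-yl group) hangs from C6, two sp3 carbons (C5, C6) away from C9 and over the enol carbon C1 of the C2/C9/benzoyl triketone. C1 can therefore reach C8 through a six-membered transition state. The O4 methyl ether fixes C3=C4 and leaves C1 as the only nucleophilic ring carbon.
- Stereochemistry: C5 comes from a catalyst-controlled Claisen shift (resolution as fallback). C1 follows from C5 because the bridge can only close cis. C7 comes from exo-face trapping of the C7 radical on the bicycle.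

Key step: step 5

Remark: the numbering is that of the bicyclo[3.3.1]nonane (C1 benzoyl bridgehead, C5 prenyl bridgehead, C9 bridging ketone) and is kept for the same carbons in all precursors. The target is drawn as the 2-hydroxy-4-oxo enol, a tautomer of the 4-hydroxy-2-oxo form released by demethylation at O4, so both are taken as one compound.

**Route**

Step 1
Reactants: 1 2,4,6-trihydroxybenzophenone
Product: 2 clusiaphenone B, [2,4,6-trihydroxy-3,5-bis(3-methylbut-2-en-1-yl)phenyl](phenyl)methanone
Conditions: prenyl bromide (2.2 equiv), KOH (5% in H2O), 0 °C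
Reagents that add atoms: prenyl bromide (1-bromo-3-methylbut-2-ene), CC(C)=CCBr
Why: Known double C-prenylation of a phloroglucinol polyanion in water, where aqueous hydroxide favours C- over O-alkylation and the two free ring carbons are the only sites that can re-aromatise; no stereocentre is formed.

Step 2
Reactants: 2 clusiaphenone B
Product: 3 [2,6-dihydroxy-4-methoxy-3,5-bis(3-methylbut-2-en-1-yl)phenyl](phenyl)methanone
Conditions: Me2SO4 (1.0 equiv), K2CO3 (1.0 equiv), acetone, 23 °C
Reagents that add atoms: dimethyl sulfate, COS(=O)(=O)OC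
Why: Williamson methylation; the 4-OH, para to the benzoyl group, is the most acidic hydroxyl and is not hydrogen-bonded to the ketone, so it should be etherified first; this methyl group later blocks C3 as a nucleophile and is removed in step 9.

Step 3
Reactants: 3 4-O-methyl ether
Product: 4 {2-hydroxy-4-methoxy-3,5-bis(3-methylbut-2-en-1-yl)-6-[(3-methylbut-2-en-1-yl)oxy]phenyl}(phenyl)methanone
Conditions: prenyl bromide (1.2 equiv), K2CO3 (1.5 equiv), DMF, 23 °C
Reagents that add atoms: prenyl bromide (1-bromo-3-methylbut-2-ene), CC(C)=CCBr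
Why: Williamson O-alkylation under K2CO3/DMF, which favours O- over C-prenylation; the two ortho hydroxyls are equivalent, and after the first is alkylated the second is held in a hydrogen bond to the ketone, so mono-etherification is expected.

Step 4
Reactants: 4 aryl prenyl ether
Product: 5 (6R)-2-benzoyl-3-hydroxy-5-methoxy-6-(2-methylbut-3-en-2-yl)-4,6-bis(3-methylbut-2-en-1-yl)cyclohexa-2,4-dien-1-one (the quaternary ring carbon is C5 of the target numbering)
Conditions: Ni(OTf)2 (10 mol %), C2-symmetric chiral N,N′-dioxide ligand from pipecolic acid and 2,6-diisopropylaniline (11 mol %), CH2Cl2, 30 °C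
Reagents that add atoms: none
Why: Proposed new method: a divalent nickel complex of the chiral N,N′-dioxide is expected to chelate the ether oxygen and the benzoyl oxygen of 4 (a β-alkoxy enone, six-membered chelate), which polarises the O–CH2 bond and lowers the barrier of the aromatic Claisen [3,3] shift through a chair transition state to C5, the ortho carbon outside the chelate (bond fixation by the 2-hydroxy ketone also favours C5 over C1), while the ligand shields one face of C5 and so sets the quaternary centre; the closest known reaction types are chiral Lewis acid-catalysed Claisen rearrangements of 2-acyl- or 2-alkoxycarbonyl-substituted allyl vinyl ethers and the catalytic enantioselective dearomative Claisen rearrangement of allyl 2-naphthyl ethers with an ortho ester, and the ligand antipode that leads to (R)-5 is to be chosen in a first screen.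

Step 5
Reactants: 5 dienone
Product: 6 2-(trimethylsilyl)ethyl (1R,5R,7R)-1-benzoyl-4-methoxy-6,6-dimethyl-3,5-bis(3-methylbut-2-en-1-yl)-2,9-dioxobicyclo[3.3.1]non-3-ene-7-carboxylate
Conditions: PdCl2(MeCN)2 (10 mol %), CuCl2 (2.5 equiv), CO (1 atm), Me3SiCH2CH2OH (10 equiv), propylene oxide (5 equiv), THF, 23 °C
Reagents that add atoms: carbon monoxide, [C-]#[O+]; 2-(trimethylsilyl)ethanol, C[Si](C)(C)CCO
Why: Proposed new method: PdCl2(MeCN)2 should bind the single monosubstituted alkene C7=C8 rather than the three trisubstituted prenyl alkenes, the enol carbon C1 then attacks the terminal carbon C8 anti to palladium, and the secondary alkylpalladium at C7 is intercepted by CO insertion (faster than β-hydride loss under 1 atm CO) and alcoholysis of the acylpalladium, after which CuCl2 returns zerovalent palladium to the divalent state. The closest known reaction types are the divalent-palladium-catalysed 6-endo hydroalkylation and oxidative alkylation of 3-butenyl β-diketones, the cyclisation/carboalkoxylation of alkenyl indoles under the same PdCl2(MeCN)2/CuCl2/CO conditions and the stoichiometric palladium-assisted alkylation–carbonylation of olefins by stabilised carbanions; new is their combination on a β-triketone enol. Ring B (C1–C8–C7–C6–C5–C9) closes in the 6-endo-trig mode, because C7 is neopentylic and 5-exo attack there would build a more strained bicyclo[3.2.1]octane. C1 is controlled by C5 (the C6–C7–C8 tether lies on one face of ring A, so the C9 bridge and the new bond must be cis), and at C7 anti addition through a chair places palladium, and after insertion with retention the ester, equatorial (exo); this centre is reset in step 7. The step needs C1 rather than C3 or oxygen to attack: the O4 methyl ether locks C3=C4 as a vinylogous ester so that C1 is the only enol carbon, and carbon attack is the known course for β-diketones that carry the alkene two sp3 carbons from the carbonyl.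

Step 6
Reactants: 6 bicyclic 2-(trimethylsilyl)ethyl ester
Product: 7 (1R,5R,7R)-1-benzoyl-4-methoxy-6,6-dimethyl-3,5-bis(3-methylbut-2-en-1-yl)-2,9-dioxobicyclo[3.3.1]non-3-ene-7-carboxylic acid
Conditions: Bu4NF (1.5 equiv), THF, 0 °C; then cold dilute HCl
Reagents that add atoms: none
Why: Fluoride-induced fragmentation of the 2-(trimethylsilyl)ethyl ester (loss of Me3SiF and ethene); the methyl enol ether, the ketones and the prenyl groups should be inert, and fluoride at 0 °C is used in place of hydroxide, which could cleave the non-enolisable 1-benzoyl β-triketone by a retro-Claisen reaction.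

Step 7
Reactants: 7 bicyclic acid
Product: 8 (1R,5R,7R)-1-benzoyl-4-methoxy-6,6-dimethyl-3,5-bis(3-methylbut-2-en-1-yl)-7-(prop-2-en-1-yl)bicyclo[3.3.1]non-3-ene-2,9-dione
Conditions: allyl phenyl sulfone (4 equiv), [Ir(dF(CF3)ppy)2(dtbbpy)]PF6 (2 mol %), K2HPO4 (1.2 equiv), DMF, blue LEDs, 23 °C
Reagents that add atoms: allyl phenyl sulfone, C=CCS(=O)(=O)c1ccccc1
Why: Photoredox decarboxylative radical allylation (oxidation of the carboxylate by the excited iridium complex, loss of CO2, SH2′ addition of the C7 radical to the allyl sulfone, β-scission of the sulfonyl radical, which is then reduced to close the cycle); the planar C7 radical should be attacked on the exo face, away from the C2–C3–C4 bridge and its C3 prenyl group, so the allyl group ends equatorial (7R), the face selectivity known for tin-mediated allylation of C7 radicals in related bicyclo[3.3.1]nonane triones.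

Step 8
Reactants: 8 C7-allyl compound
Product: 9 (1R,5R,7R)-1-benzoyl-4-methoxy-6,6-dimethyl-3,5,7-tris(3-methylbut-2-en-1-yl)bicyclo[3.3.1]non-3-ene-2,9-dione
Conditions: second-generation Grubbs catalyst RuCl2(H2IMes)(PCy3)(=CHPh) (10 mol %), 2-methylbut-2-ene/CH2Cl2, 40 °C
Reagents that add atoms: 2-methylbut-2-ene, CC=C(C)C
Why: Olefin cross-metathesis of the terminal allyl group with 2-methylbut-2-ene as co-solvent, a standard allyl-to-prenyl conversion; the existing prenyl groups can only exchange degenerately and no stereocentre is touched.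

Step 9
Reactants: 9 O4-methyl ether of the target
Product: 10 target, (1S,5R,7R)-1-benzoyl-2-hydroxy-6,6-dimethyl-3,5,7-tris(3-methylbut-2-en-1-yl)bicyclo[3.3.1]non-2-ene-4,9-dione
Conditions: LiCl (10 equiv), DMSO, 120 °C; then 1 M HCl
Reagents that add atoms: none
Why: Krapcho-type SN2 demethylation of the vinylogous methyl ester by chloride, a usual last step for such bicyclic methyl enol ethers; it frees the C2/C4 vinylogous acid, which is the target in its drawn tautomer, and avoids hydroxide, which could cleave the 1-benzoyl triketone.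

**Compound list**

1 | 2,4,6-trihydroxybenzophenone | O=C(c1ccccc1)c1c(O)cc(O)cc1O | starting material
2 | clusiaphenone B, [2,4,6-trihydroxy-3,5-bis(3-methylbut-2-en-1-yl)phenyl](phenyl)methanone | CC(C)=CCc1c(O)c(CC=C(C)C)c(O)c(C(=O)c2ccccc2)c1O | intermediate
3 | [2,6-dihydroxy-4-methoxy-3,5-bis(3-methylbut-2-en-1-yl)phenyl](phenyl)methanone | CC(C)=CCc1c(OC)c(CC=C(C)C)c(O)c(C(=O)c2ccccc2)c1O | intermediate
4 | {2-hydroxy-4-methoxy-3,5-bis(3-methylbut-2-en-1-yl)-6-[(3-methylbut-2-en-1-yl)oxy]phenyl}(phenyl)methanone | CC(C)=CCOc1c(CC=C(C)C)c(OC)c(CC=C(C)C)c(O)c1C(=O)c1ccccc1 | intermediate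
5 | (6R)-2-benzoyl-3-hydroxy-5-methoxy-6-(2-methylbut-3-en-2-yl)-4,6-bis(3-methylbut-2-en-1-yl)cyclohexa-2,4-dien-1-one | C=CC(C)(C)[C@](CC=C(C)C)(C(OC)=C(CC=C(C)C)C(O)=C1C(=O)c2ccccc2)C1=O | intermediate
6 | 2-(trimethylsilyl)ethyl (1R,5R,7R)-1-benzoyl-4-methoxy-6,6-dimethyl-3,5-bis(3-methylbut-2-en-1-yl)-2,9-dioxobicyclo[3.3.1]non-3-ene-7-carboxylate | CC(C)=CCC1=C(OC)[C@@]2(CC=C(C)C)C(C)(C)[C@H](C(=O)OCC[Si](C)(C)C)C[C@@](C(=O)c3ccccc3)(C1=O)C2=O | intermediate
7 | (1R,5R,7R)-1-benzoyl-4-methoxy-6,6-dimethyl-3,5-bis(3-methylbut-2-en-1-yl)-2,9-dioxobicyclo[3.3.1]non-3-ene-7-carboxylic acid | CC(C)=CCC1=C(OC)[C@@]2(CC=C(C)C)C(C)(C)[C@H](C(=O)O)C[C@@](C(=O)c3ccccc3)(C1=O)C2=O | intermediate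
8 | (1R,5R,7R)-1-benzoyl-4-methoxy-6,6-dimethyl-3,5-bis(3-methylbut-2-en-1-yl)-7-(prop-2-en-1-yl)bicyclo[3.3.1]non-3-ene-2,9-dione | CC(C)=CCC1=C(OC)[C@@]2(CC=C(C)C)C(C)(C)[C@H](CC=C)C[C@@](C(=O)c3ccccc3)(C1=O)C2=O | intermediate
9 | (1R,5R,7R)-1-benzoyl-4-methoxy-6,6-dimethyl-3,5,7-tris(3-methylbut-2-en-1-yl)bicyclo[3.3.1]non-3-ene-2,9-dione | CC(C)=CCC1=C(OC)[C@@]2(CC=C(C)C)C(C)(C)[C@H](CC=C(C)C)C[C@@](C(=O)c3ccccc3)(C1=O)C2=O | intermediate
10 | (1S,5R,7R)-1-benzoyl-2-hydroxy-6,6-dimethyl-3,5,7-tris(3-methylbut-2-en-1-yl)bicyclo[3.3.1]non-2-ene-4,9-dione | CC(C)=CCC1=C(O)[C@]2(C(=O)c3ccccc3)C[C@@H](CC=C(C)C)C(C)(C)[C@](CC=C(C)C)(C1=O)C2=O | target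

**Count and risks**

Total step count: 9. Longest linear sequence: 9 steps, from 1.

Steps most likely to fail:

1. Step 5 (Proposed new method). β-Hydride loss at C7 may outrun CO insertion, oxygen instead of carbon may attack the palladium-bound alkene, or the tetrasubstituted enol carbon may be too weak a nucleophile to cyclise at all. The fallback uses known chemistry, sets out from 5 and comes back at 7. The monosubstituted alkene of 5 is hydroborated chemoselectively with 9-BBN (THF; NaBO3 oxidation) to the primary alcohol F1, which is oxidised with Dess–Martin periodinane to the aldehyde F2. α-Methylenation (aqueous CH2O, pyrrolidine, propionic acid) gives the 2-substituted acrolein F3, whose new methylene carbon takes the role of C8 while the former vinyl terminus becomes the aldehyde carbon. Intramolecular Michael addition of C1 (catalytic Et3N, CH2Cl2), the known closing step of alkylative dearomatisation–annulation routes to such triones, gives the bicyclic aldehyde F4, equatorial after equilibration through its enol. Pinnick oxidation (NaClO2, NaH2PO4, 2-methylbut-2-ene, t-BuOH/H2O) then returns to acid 7.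

2. Step 4 (Proposed new method). Face control may be poor because the free phenol competes for nickel, a second [3,3] (Cope) shift may carry the 2-methylbut-3-en-2-yl group from C5 on to C3, or the prenyl ether may ionise and recombine as a normal prenyl group. The fallback uses known chemistry, sets out from 4 and comes back at 5. An achiral Claisen rearrangement catalysed by Eu(fod)3 (CHCl3, 40 °C) gives the racemic dienone F5. Acylation of its enol hydroxyl with (1S)-camphanic chloride (Et3N, DMAP, CH2Cl2) gives two diastereomeric enol esters that are separated by chromatography, the one with the (R)-configured ring carbon being the camphanate F6. Methanolysis (K2CO3, MeOH, 0 °C) releases 5.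

3. Step 7. Capture of the hindered secondary C7 radical by the unactivated allyl sulfone may be too slow, so that hydrogen abstraction from the medium gives the C7-unsubstituted product, and some attack from the endo face may erode the selectivity. The fallback changes the radical precursor and the chain carrier, sets out from 7 and comes back at 8. Acid 7 is converted (N-hydroxypyridine-2-thione, DCC) into the Barton ester F7, which on irradiation with CHI3 undergoes Barton iododecarboxylation to the secondary iodide F8. Keck allylation (Bu3SnCH2CH=CH2, AIBN, benzene, 80 °C), a chain without hydrogen donors, then gives 8.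

**Further compounds**

F1 | step 5 | (6R)-2-benzoyl-3-hydroxy-6-(4-hydroxy-2-methylbutan-2-yl)-5-methoxy-4,6-bis(3-methylbut-2-en-1-yl)cyclohexa-2,4-dien-1-one | OCCC(C)(C)[C@](CC=C(C)C)(C(OC)=C(CC=C(C)C)C(O)=C1C(=O)c2ccccc2)C1=O
F2 | step 5 | 3-[(1R)-3-benzoyl-4-hydroxy-6-methoxy-1,5-bis(3-methylbut-2-en-1-yl)-2-oxocyclohexa-3,5-dien-1-yl]-3-methylbutanal | O=CCC(C)(C)[C@](CC=C(C)C)(C(OC)=C(CC=C(C)C)C(O)=C1C(=O)c2ccccc2)C1=O
F3 | step 5 | 3-[(1R)-3-benzoyl-4-hydroxy-6-methoxy-1,5-bis(3-methylbut-2-en-1-yl)-2-oxocyclohexa-3,5-dien-1-yl]-3-methyl-2-methylidenebutanal | C=C(C=O)C(C)(C)[C@](CC=C(C)C)(C(OC)=C(CC=C(C)C)C(O)=C1C(=O)c2ccccc2)C1=O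
F4 | step 5 | (1R,5R,7R)-1-benzoyl-4-methoxy-6,6-dimethyl-3,5-bis(3-methylbut-2-en-1-yl)-2,9-dioxobicyclo[3.3.1]non-3-ene-7-carbaldehyde | CC(C)=CCC1=C(OC)[C@@]2(CC=C(C)C)C(C)(C)[C@H](C=O)C[C@@](C(=O)c3ccccc3)(C1=O)C2=O
F5 | step 4 | racemic 2-benzoyl-3-hydroxy-5-methoxy-6-(2-methylbut-3-en-2-yl)-4,6-bis(3-methylbut-2-en-1-yl)cyclohexa-2,4-dien-1-one | C=CC(C)(C)C1(CC=C(C)C)C(OC)=C(CC=C(C)C)C(O)=C(C(=O)c2ccccc2)C1=O
F6 | step 4 | (1S,4R)-camphanate ester of the enol hydroxyl of (6R)-5 | C=CC(C)(C)[C@](CC=C(C)C)(C(OC)=C(CC=C(C)C)C(OC(=O)[C@@]34CC[C@@](C)(C(=O)O3)C4(C)C)=C1C(=O)c2ccccc2)C1=O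
F7 | step 7 | 2-thioxopyridin-1(2H)-yl ester (Barton ester) of acid 7 | CC(C)=CCC1=C(OC)[C@@]2(CC=C(C)C)C(C)(C)[C@H](C(=O)ON4C=CC=CC4=S)C[C@@](C(=O)c3ccccc3)(C1=O)C2=O
F8 | step 7 | (1R,5R)-1-benzoyl-7-iodo-4-methoxy-6,6-dimethyl-3,5-bis(3-methylbut-2-en-1-yl)bicyclo[3.3.1]non-3-ene-2,9-dione, C7 epimers | CC(C)=CCC1=C(OC)[C@@]2(CC=C(C)C)C(C)(C)C(I)C[C@@](C(=O)c3ccccc3)(C1=O)C2=O
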